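The data are calculated with made-up constants; scatter was added.

A small charge, maple, and a larger one, birch, have run. The flask now takes 20 mM of each substrate, more than either earlier run.

the same everywhere: gas 2.6 mM (held); free catalyst 20 µM
- maple: left-handed substrate 10 mM; right-handed substrate 10 mM; run made earlier
- birch: left-handed substrate 15 mM; right-handed substrate 15 mM; run made earlier
- flask: left-handed substrate 20 mM; right-handed substrate 20 mM; time 10 h

| run | time / h | right-handed substrate / % | left-handed substrate / % |
|---|---|---|---|
| maple | 0.500 | 48.5 | 21.5 |
| maple | 1.50 | 50.0 | 8.1 |
| maple | 3.00 | 49.0 | 3.6 |
| maple | 4.00 | 50.7 | 1.8 |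
| maple | 6.00 | 48.0 | 2.7 |
| maple | 8.00 | 48.1 | 0.2 |
| birch | 1.33 | 48.3 | 8.1 |
| birch | 2.50 | 48.9 | 4.8 |
| birch | 4.00 | 48.0 | 2.2 |
| birch | 5.00 | 47.7 | 1.7 |
| birch | 6.00 | 48.0 | 2.5 |
| birch | 8.00 | 48.9 | 1.2 |

(each reading ± 1 percentage point)

- free catalyst is single-handed; left-handed substrate and right-handed substrate are mirror images of each other, charged as a racemate, each of them at the stated concentration
- at the start none of the gas is in solution

1. whether the excess of right-handed substrate over left-handed substrate among what is left of the two reaches 90% by 10 h (yes / no)
2. the highest excess of right-handed substrate over left-handed substrate among what is left of the two up to 10 h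

A racemate is the zero of the scale. So I measure by the separation, ln([right-handed substrate]/[left-handed substrate]), which starts at zero. An excess of 90% asks for 2.94; call this the needed separation. Maple reads 2.61 at 3.00 h and 3.34 at 4.00 h.

Two views part over the flask. The first says the catalyst dies by the clock, so percentages do not depend on the charge. At 4.00 h, maple reads 1.8% of left-handed substrate and birch reads 2.2%. The forecast takes this side: yes, with a top of 94%, “assuming no new limit appears at 20 mM”. My own figure differs slightly. The latest readings, maple from 4.00 h and birch from 5.00 h, pooled, give a plateau separation of 3.36. That is above the need, and it corresponds to an excess of 93.3%, just under the forecast.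

The second view is exactly such a new limit: each catalyst makes a set number of turnovers. Maple's last reading, 0.2%, counts as finished within the scatter. Birch's, 1.2%, counts as stopped, after 14.6 mM of left-handed substrate. The flask stopped there would reach a separation of 1.31, below the need. This view answers no.

The flask answers yes, with a top of 94.7%.

    left-handed product ⇌ right-handed product (k = 0.00348 /h)
    free catalyst → spent catalyst (k = 0.554 /h)
    reagent + free catalyst + left-handed substrate → free catalyst + left-handed product (k = 11700 /M²/s)
    gas ⇌ reagent, rate k4*(csat - [reagent]) (kL = 45.1 /h)
    reagent + free catalyst + right-handed substrate → free catalyst + right-handed product (k = 2.79 × 10⁵ /M²/h)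

By 10.0 h the flask has used 19.5 mM of left-handed substrate, more than the count view's 14.6 mM. That view keeps the range up to its count, and maple's charge of 10 mM lies within it. At 10.0 h the flask holds 0.393% of its free catalyst. The top is a separation of 3.60, above the needed 2.94 by 0.664, and the need was crossed at 3.18 h.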